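The route rests on disconnecting the C8–OMe bond of ring A. In the target, C5–OH and C8–OMe lie para to each other across the A ring, which is exactly what a para-quinone monoketal delivers on two-electron reduction. One iodine(III) oxidation in methanol converts a 5-hydroxy-6,7-dimethoxyflavone, whose C8 is the only unsubstituted A-ring carbon, into the 8,8-dimethoxy dienone, so the C8 oxygen arrives already differentiated from O5. The precursor is built from 3,4,5-trimethoxyphenol and methoxyhydroquinone by a chalcone/iodine–DMSO flavone synthesis. Its B-ring hydroquinone is masked as benzyl ethers, and the peri 5-methyl ether is removed with chelation-selective magnesium iodide. Zinc reduction and hydrogenolysis finish.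

Key step: step 7

Remark: the target has no stereocentre or other stereogenic element, so no enantiocontrol is needed; the E-alkene of 7 and the racemic centre of 8 vanish on aromatisation. Ketone 6 is believed to be purchasable, which would save step 3.

Step 1
Reactants: 1 methoxyhydroquinone (2-methoxybenzene-1,4-diol)
Product: 2 1,4-bis(benzyloxy)-2-methoxybenzene
Conditions: BnBr (2.4 equiv), K2CO3 (3 equiv), DMF, N2, rt → 60 °C
Reagents that add atoms: benzyl bromide BrCc1ccccc1
Why: Williamson ether synthesis on both phenols; the inert atmosphere keeps the hydroquinone dianion from oxidising to the quinone.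

Step 2
Reactants: 2 1,4-bis(benzyloxy)-2-methoxybenzene
Product: 4 2,5-bis(benzyloxy)-4-methoxybenzaldehyde, via iminium salt 3 (not isolated)
Conditions: POCl3 (1.5 equiv), DMF, 0 → 75 °C; then ice–water, 50 °C
Reagents that add atoms: N,N-dimethylformamide CN(C)C=O; water O
Why: Vilsmeier–Haack formylation should go to C5 of 2, which is para to the methoxyl and ortho to a benzyloxy group (C3 is flanked by two alkoxy groups and C6 has only one ortho donor), the same orientation as 1,2,4-trimethoxybenzene giving 2,4,5-trimethoxybenzaldehyde.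

Step 3
Reactants: 5 3,4,5-trimethoxyphenol
Product: 6 1-(6-hydroxy-2,3,4-trimethoxyphenyl)ethan-1-one
Conditions: AcOH (excess), BF3·OEt2 (3 equiv), 90 °C; then H2O
Reagents that add atoms: acetic acid CC(=O)O
Why: Friedel–Crafts (Nencki-type) C-acylation ortho to the phenol, where the two ortho positions are equivalent and the para position is blocked; the product is held as its BF2 chelate until aqueous work-up.

Step 4
Reactants: 6 1-(6-hydroxy-2,3,4-trimethoxyphenyl)ethan-1-one; 4 2,5-bis(benzyloxy)-4-methoxybenzaldehyde
Product: 7 (E)-3-[2,5-bis(benzyloxy)-4-methoxyphenyl]-1-(6-hydroxy-2,3,4-trimethoxyphenyl)prop-2-en-1-one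
Conditions: KOH (50% aq., 5 equiv), EtOH, rt, 24–48 h; then cold dil. HCl
Reagents that add atoms: none
Why: Claisen–Schmidt condensation of a methyl ketone with a non-enolisable aldehyde; E1cB dehydration should give the conjugated E-enone, and the benzyl ethers are inert to hydroxide.

Step 5
Reactants: 7 (E)-3-[2,5-bis(benzyloxy)-4-methoxyphenyl]-1-(6-hydroxy-2,3,4-trimethoxyphenyl)prop-2-en-1-one
Product: 9 2-[2,5-bis(benzyloxy)-4-methoxyphenyl]-5,6,7-trimethoxy-4H-chromen-4-one, via flavanone 8 (not isolated)
Conditions: I2 (10 mol%), DMSO, 130 °C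
Reagents that add atoms: none
Why: iodine/DMSO oxidative cyclisation of a 2'-hydroxychalcone: 6-endo oxa-Michael addition gives the flavanone, α-iodination and loss of HI give the flavone, and DMSO reoxidises HI to I2; benzyl aryl ethers are routinely carried through these conditions.

Step 6
Reactants: 9 2-[2,5-bis(benzyloxy)-4-methoxyphenyl]-5,6,7-trimethoxy-4H-chromen-4-one
Product: 10 2-[2,5-bis(benzyloxy)-4-methoxyphenyl]-5-hydroxy-6,7-dimethoxy-4H-chromen-4-one
Conditions: MgI2 (anhydrous, 3 equiv), toluene–Et2O, 80 °C; then cold 1 M HCl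
Reagents that add atoms: none
Why: chelation-directed ether cleavage: magnesium bridges the C4 carbonyl and O5 in a six-membered chelate and iodide removes the activated methyl by SN2, while the benzyl ethers and the other methyl ethers lack a second donor and should resist this weak Lewis acid (boron or aluminium halides would also strip the benzyl groups).

Step 7
Reactants: 10 2-[2,5-bis(benzyloxy)-4-methoxyphenyl]-5-hydroxy-6,7-dimethoxy-4H-chromen-4-one
Product: 12 2-[2,5-bis(benzyloxy)-4-methoxyphenyl]-6,7,8,8-tetramethoxy-4H-chromene-4,5(8H)-dione, via 8-methoxyphenol 11 (not isolated)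
Conditions: PhI(OAc)2 (2.3 equiv), MeOH–CH2Cl2 (4:1), 0 °C → rt
Reagents that add atoms: methanol CO
Why: The 5-phenol displaces acetate on iodine(III), and departure of iodobenzene from the aryloxy-iodane leaves a phenoxenium-type species that methanol captures at C8, para to O5, giving 8-methoxyphenol 11 after tautomerisation. Because 11 is more electron-rich than 10, a second equivalent of oxidant converts it at once and methanol adds to the C8 oxocarbenium carbon, so the sequence runs through to the 8,8-dimethoxy-2,5-cyclohexadienone 12 at a single oxidation level. The closest known reaction type is the PhI(OAc)2/methanol conversion of para-unsubstituted phenols into para-quinone monoketals. No ring is closed and no stereocentre is formed, since C8 carries two identical methoxyl groups. The step needs para (C8) over ipso-ortho (C6) capture on ring A, and ring A over ring B: C8 is the only C–H on ring A and is unhindered, whereas C6 is wedged between the C5 and C7 substituents and its twisted methoxyl stabilises charge poorly, and ring B carries no free phenol and is deactivated by conjugation with the pyranone. Any ortho monoketal that does form should be returned to 10 by the reduction of step 8 and can be recycled.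

Step 8
Reactants: 12 2-[2,5-bis(benzyloxy)-4-methoxyphenyl]-6,7,8,8-tetramethoxy-4H-chromene-4,5(8H)-dione
Product: 11 2-[2,5-bis(benzyloxy)-4-methoxyphenyl]-5-hydroxy-6,7,8-trimethoxy-4H-chromen-4-one
Conditions: Zn dust (10 equiv), glacial AcOH–THF (1:4), 0 °C → rt
Reagents that add atoms: none
Why: dissolving-metal reduction of a para-quinone monoketal to a 4-alkoxyphenol: two-electron transfer to the cross-conjugated dienone gives the C5 enolate, which expels one C8 methoxide and rearomatises ring A; water-free acid avoids ketal hydrolysis, and the chromone enone and benzyl ethers are inert to Zn/AcOH at rt.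

Step 9
Reactants: 11 2-[2,5-bis(benzyloxy)-4-methoxyphenyl]-5-hydroxy-6,7,8-trimethoxy-4H-chromen-4-one
Product: 13 2-(2,5-dihydroxy-4-methoxyphenyl)-5-hydroxy-6,7,8-trimethoxy-4H-chromen-4-one (target)
Conditions: H2 (1 atm), 10% Pd/C, EtOAc–MeOH (degassed), rt; filtration and concentration under N2
Reagents that add atoms: none
Why: catalytic hydrogenolysis of the two benzyl aryl ethers; at 1 atm and rt the chromone C2=C3 bond and the methyl ethers should survive, and inert handling protects the electron-rich B-ring hydroquinone from air oxidation.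

Compound list
1 | methoxyhydroquinone (2-methoxybenzene-1,4-diol) | COc1cc(O)ccc1O | starting material
2 | 1,4-bis(benzyloxy)-2-methoxybenzene | COc1cc(OCc2ccccc2)ccc1OCc1ccccc1 | intermediate
3 | [2,5-bis(benzyloxy)-4-methoxybenzylidene]dimethyliminium dichlorophosphate | COc1cc(OCc2ccccc2)c(C=[N+](C)C)cc1OCc1ccccc1.[O-]P(=O)(Cl)Cl | intermediate (not isolated)
4 | 2,5-bis(benzyloxy)-4-methoxybenzaldehyde | COc1cc(OCc2ccccc2)c(C=O)cc1OCc1ccccc1 | intermediate
5 | 3,4,5-trimethoxyphenol | COc1cc(O)cc(OC)c1OC | starting material
6 | 1-(6-hydroxy-2,3,4-trimethoxyphenyl)ethan-1-one | CC(=O)c1c(O)cc(OC)c(OC)c1OC | intermediate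
7 | (E)-3-[2,5-bis(benzyloxy)-4-methoxyphenyl]-1-(6-hydroxy-2,3,4-trimethoxyphenyl)prop-2-en-1-one | COc1cc(OCc2ccccc2)c(/C=C/C(=O)c2c(O)cc(OC)c(OC)c2OC)cc1OCc1ccccc1 | intermediate
8 | 2-[2,5-bis(benzyloxy)-4-methoxyphenyl]-5,6,7-trimethoxychroman-4-one (racemic) | COc1cc(OCc2ccccc2)c(C2CC(=O)c3c(OC)c(OC)c(OC)cc3O2)cc1OCc1ccccc1 | intermediate (not isolated)
9 | 2-[2,5-bis(benzyloxy)-4-methoxyphenyl]-5,6,7-trimethoxy-4H-chromen-4-one | COc1cc2oc(-c3cc(OCc4ccccc4)c(OC)cc3OCc3ccccc3)cc(=O)c2c(OC)c1OC | intermediate
10 | 2-[2,5-bis(benzyloxy)-4-methoxyphenyl]-5-hydroxy-6,7-dimethoxy-4H-chromen-4-one | COc1cc2oc(-c3cc(OCc4ccccc4)c(OC)cc3OCc3ccccc3)cc(=O)c2c(O)c1OC | intermediate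
11 | 2-[2,5-bis(benzyloxy)-4-methoxyphenyl]-5-hydroxy-6,7,8-trimethoxy-4H-chromen-4-one | COc1c(OC)c2oc(-c3cc(OCc4ccccc4)c(OC)cc3OCc3ccccc3)cc(=O)c2c(O)c1OC | intermediate (formed in the flask in step 7, isolated in step 8)
12 | 2-[2,5-bis(benzyloxy)-4-methoxyphenyl]-6,7,8,8-tetramethoxy-4H-chromene-4,5(8H)-dione | COC1=C(OC)C(OC)(OC)C2=C(C1=O)C(=O)C=C(c1cc(OCc3ccccc3)c(OC)cc1OCc1ccccc1)O2 | intermediate
13 | 2-(2,5-dihydroxy-4-methoxyphenyl)-5-hydroxy-6,7,8-trimethoxy-4H-chromen-4-one | COc1cc(O)c(-c2cc(=O)c3c(O)c(OC)c(OC)c(OC)c3o2)cc1O | target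

Total step count: 9. Longest linear sequence: 8 steps (1 → 2 → 4 → 7 → 9 → 10 → 12 → 11 → 13).

Steps most likely to fail

Step 7. Methanol capture may lose regiocontrol, with ipso attack at the methoxylated ortho carbon C6 giving an ortho-quinone monoketal. Ligand exchange of the hydrogen-bonded 5-hydroxyl may be slow, and ring B may suffer competing oxidation. The fallback sets out from 10 and returns at 11, bypassing 12. Elbs persulfate oxidation (K2S2O8, aqueous KOH/pyridine, 0 °C → rt) should attack the phenolate para to O5 and give potassium 2-[2,5-bis(benzyloxy)-4-methoxyphenyl]-5-hydroxy-6,7-dimethoxy-4-oxo-4H-chromen-8-yl sulfate F1. Warm dilute HCl with Na2SO3 should hydrolyse the sulfate ester to 2-[2,5-bis(benzyloxy)-4-methoxyphenyl]-5,8-dihydroxy-6,7-dimethoxy-4H-chromen-4-one F2. MeI (1.1 equiv), K2CO3, acetone under N2 should then methylate only the non-chelated 8-hydroxyl, giving 11.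

Step 6. Chemoselectivity may erode, with ether cleavage spreading to the benzyl groups or to the 6-methyl ether, or the chelated demethylation may stall. The fallback sets out from 9 and returns at 10. BCl3 (excess) with pentamethylbenzene in CH2Cl2, −78 → 0 °C, should cleave the chelated 5-methyl ether and both benzyl ethers to give 2-(2,5-dihydroxy-4-methoxyphenyl)-5-hydroxy-6,7-dimethoxy-4H-chromen-4-one F3. BnBr (2.1 equiv), K2CO3, acetone under N2 should then re-benzylate only the two B-ring phenols, because the hydrogen-bonded 5-hydroxyl resists mild alkylation, giving 10.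

Step 8. Acid-promoted hydrolysis of the ketal may outrun electron transfer, so that reduction ends with loss of the C8 methyl group. The fallback sets out from 12 and returns at 11. The ketal is hydrolysed on purpose (aqueous oxalic acid, THF, rt) to 2-[2,5-bis(benzyloxy)-4-methoxyphenyl]-6,7-dimethoxy-4H-chromene-4,5,8-trione F4. Na2S2O4 (EtOAc/water) should reduce this quinone to the 5,8-dihydroxyflavone F2 described in the first fallback, and the same selective 8-O-methylation (MeI, K2CO3, acetone, N2) should give 11.

Further compounds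
F1 | step 7 | potassium 2-[2,5-bis(benzyloxy)-4-methoxyphenyl]-5-hydroxy-6,7-dimethoxy-4-oxo-4H-chromen-8-yl sulfate | COc1c(OS(=O)(=O)[O-])c2oc(-c3cc(OCc4ccccc4)c(OC)cc3OCc3ccccc3)cc(=O)c2c(O)c1OC.[K+]
F2 | step 7 | 2-[2,5-bis(benzyloxy)-4-methoxyphenyl]-5,8-dihydroxy-6,7-dimethoxy-4H-chromen-4-one | COc1c(O)c2oc(-c3cc(OCc4ccccc4)c(OC)cc3OCc3ccccc3)cc(=O)c2c(O)c1OC
F3 | step 6 | 2-(2,5-dihydroxy-4-methoxyphenyl)-5-hydroxy-6,7-dimethoxy-4H-chromen-4-one | COc1cc2oc(-c3cc(O)c(OC)cc3O)cc(=O)c2c(O)c1OC
F4 | step 8 | 2-[2,5-bis(benzyloxy)-4-methoxyphenyl]-6,7-dimethoxy-4H-chromene-4,5,8-trione | COC1=C(OC)C(=O)C2=C(C1=O)C(=O)C=C(c1cc(OCc3ccccc3)c(OC)cc1OCc1ccccc1)O2
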